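## Analysis of the target

Phenylcandilide B, numbered 19 here, is a benzofuran whose furan ring carries a methyl group at C3 and a methoxycarbonylmethyl arm at C2. Its benzene ring (ring A) carries methoxy groups at C4 and C7, a 4-hydroxyphenyl group (ring B) at C6 and its only hydrogen at C5. The molecule has no stereocentre, so the whole problem is one of regiochemistry and of the order of events. Three groups need care: the para-dimethoxyarene, which is a masked quinone and is easily oxidized; the acidic methylene of the heteroarylacetic ester; and the phenol of ring B, which must stay distinguishable from the two methyl ethers of ring A. The difficulty lies in ring A, substituted at five of its six carbons: substitution chemistry on a preformed benzofuran would have to tell C5 from C6 and place two oxygens para to each other. The strategy rests on the fact that C4 and C7 both bear oxygen, so that ring A is the bis-enol of a furan-fused cyclohex-2-ene-1,4-dione in which C5 and C6 are the two carbonyl α-carbons. Cutting C5–C6 opens ring A to a furan with an acetyl group on the carbon that becomes C3a and an arylacetyl group on the carbon that becomes C7a, so the position of ring B follows from connectivity and not from selectivity.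

## Retrosynthetic reasoning

The benzyl–oxygen bond of 18 is cut first. The phenol of 19 is thus masked as a benzyl ether through all base and oxidant chemistry and is freed at the end by hydrogenolysis, which touches neither methyl ether nor the ester.

The C2–CH2 bond of 18 is cut next, which leads to iodide 17. The ester arm is brought in late and at its final oxidation level by a palladium-catalysed transfer of the two-carbon ester unit onto C2. Had it been present earlier, its acidic methylene would have been a third enolizable site in the key step.

The C2–I bond of 17 is traced to the C2–H bond of 15. C2 is the one position of 15 that a strong base removes selectively, so no directing or blocking group is needed.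

The two O–CH3 bonds of 15 are cut to reach dione 13 through its aromatic tautomer 14. The forward reaction has only to enolize 13, which aromatizes ring A, and to cap both phenoxide oxygens.

The C5–C6 bond of 13 is the strategic cut and leads to diketone 11 through its bis-enolate 12. Both carbons are enolate carbons, so the bond must be made by removing two electrons. What is gained is ring A with both oxygens, the aryl group and the lone hydrogen already in place. The forward reaction must join the two α-carbons faster than either enolate can attack the neighbouring carbonyl.

The bond between the furan and the acetyl group of 11 is cut to give bromide 9, enol ether 10 being the link. The bromine of 9 is thus replaced by an acetyl anion equivalent under neutral conditions, which suits the base-sensitive 1,4-dicarbonyl array.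

The bond between the furan and the arylacetyl group of 9 is cut to give furan 3 and amide 6. The bromine of 3 first makes the adjacent furan proton the most acidic one and later becomes the handle for the acetyl group.

Amide 6 comes from acid 4 by way of 5. Furan 3 comes from dibromide 1 by way of 2, using one of two equivalent bromines for a methyl group.

## Alternatives that were turned down

Alternative 1: The furan ring is closed last by cutting C3–C3a. The substrate is the racemic aryl ether A1, a 2-bromophenyl ether of methyl 3-hydroxypent-4-enoate. Zerovalent palladium inserts into the aryl–bromine bond, the aryl group adds in a 5-exo mode to the inner alkene carbon, and β-hydride elimination with double-bond migration gives the 3-methylbenzofuran A2, which is the same compound as 18.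
- For it: the cyclization type is well established, and it delivers the whole skeleton with the ester arm one hydrogenolysis from the target. In end-game economy it is stronger than the chosen route, which needs four steps after its key step.
- Against it: A1 is both an allylic aryl ether and a β-aryloxy ester. Zerovalent palladium can ionize it to an allyl complex and a phenoxide, and the base of the reaction can expel the phenoxide by β-elimination. The ring-A regiochemistry is also left unsolved, since the aromatic core of A1 is a pentasubstituted benzene that must be assembled by selective aromatic substitutions.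
- Comparison: the chosen strategy gives up the short end game and in return obtains the substitution pattern of ring A from the connectivity of a diketone.

Alternative 2: Ring B is built from acyclic carbons. Through its enamine, aldehyde A3 adds to the enone but-3-en-2-one A4, and aldol condensation closes the racemic cyclohexenone A5, which must then be dehydrogenated to the phenol 19.
- For it: classical, metal-free bond formation, and no phenol protecting group, a point on which it is stronger.
- Against it: it spends its key step on the one part of the molecule that can be bought as an intact aryl building block. A3 has a second acidic methylene, that of the ester arm, which competes in the conjugate addition to A4. The final dehydrogenation of A5 needs an oxidant in the presence of an electron-rich dimethoxybenzofuran. The construction of ring A with a two-carbon aldehyde arm at C6, as in A3, remains as hard as before.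
- Comparison: the chosen strategy pays one benzyl group and brings ring B in unchanged from acid 4.

Alternative 3: Ring A is made by cutting C3a–C4. Furyllithium A7 adds to the aryl cyclobutenedione A6 to give the racemic 4-hydroxycyclobutenone A8. Heating opens A8 to a dienylketene that closes onto the free furan β-carbon and tautomerizes to hydroquinone A9.
- For it: it is convergent, needs no oxidant and no strong base in the ring-forming event, fixes the regiochemistry by connectivity as the chosen route does, and already carries the two-carbon arm. In the reliability of the ring closure it is the stronger strategy.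
- Against it: neither fragment is at hand. A6, with a free vinylic hydrogen, and the 2,3-disubstituted furan core of A7 each need several steps. A7 must add to the right carbonyl of the unsymmetrical dione A6. After A9 there remain methylation, desilylation, oxidation to the acid, esterification and hydrogenolysis.
- Comparison: the chosen strategy accepts a riskier ring closure and in return reaches its precursor in three linear steps from a commercial furan and a commercial arylacetic acid.

Key step: step 5

## Remarks on the chemistry

- Dione 13 and hydroquinone 14 are tautomers. The coupling should deliver 13, which may enolize in part to 14 during isolation. Step 6 takes either form to 15, so the crude product is carried on without separating them.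
- Compounds 1 and 4 and all reagents are taken to be commercial.

## Route

Step 1
Reactants: 1 3,4-dibromofuran
Product: 3 3-bromo-4-methylfuran, via (4-bromofuran-3-yl)lithium 2 (not isolated)
Conditions: n-BuLi (1.0 equiv), Et2O, −78 °C; MeI, −78 → 0 °C
Reagents that add atoms: iodomethane, CI
Why: Bromine–lithium exchange at one of two equivalent C–Br bonds followed by SN2 methylation; at −78 °C the 3-furyllithium should neither isomerize to a 2-lithio species nor undergo a second exchange.

Step 2
Reactants: 4 4-(benzyloxy)phenylacetic acid
Product: 6 2-[4-(benzyloxy)phenyl]-N-methoxy-N-methylacetamide, via acyl imidazolide 5 (not isolated)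
Conditions: 1,1'-carbonyldiimidazole, CH2Cl2, rt; MeNH(OMe)·HCl, rt
Reagents that add atoms: N,O-dimethylhydroxylamine hydrochloride, CNOC.Cl
Why: Weinreb amide formation through the acyl imidazolide; the imidazole set free takes up the HCl of the amine salt.

Step 3
Reactants: 3 3-bromo-4-methylfuran; 6 2-[4-(benzyloxy)phenyl]-N-methoxy-N-methylacetamide
Product: 9 2-[4-(benzyloxy)phenyl]-1-(3-bromo-4-methylfuran-2-yl)ethan-1-one, via (3-bromo-4-methylfuran-2-yl)lithium 7 (not isolated), via lithium hemiaminal alkoxide 8 (not isolated)
Conditions: LiN(i-Pr)2 (1.0 equiv), THF, −78 °C; 6, −78 → −40 °C; aq. NH4Cl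
Reagents that add atoms: none
Why: Directed ortho-metalation and Weinreb ketone synthesis: the amide base removes the furan α-proton next to bromine, the most acidic one through the inductive effect of the halogen, without bromine–lithium exchange; addition of 7 to the N-methoxy-N-methylamide stops at the chelated adduct 8, which shields the new, easily enolized ketone from base until the quench.

Step 4
Reactants: 9 2-[4-(benzyloxy)phenyl]-1-(3-bromo-4-methylfuran-2-yl)ethan-1-one
Product: 11 1-(3-acetyl-4-methylfuran-2-yl)-2-[4-(benzyloxy)phenyl]ethan-1-one, via 1-ethoxyvinyl enol ether 10 (not isolated)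
Conditions: Bu3SnC(OEt)=CH2, Pd(PPh3)4 (cat.), CuI (cat.), toluene, 100 °C; then 1 M HCl, THF, rt
Reagents that add atoms: tributyl(1-ethoxyvinyl)stannane, CCCC[Sn](CCCC)(CCCC)C(=C)OCC; water, O
Why: Stille coupling with an acetyl anion equivalent: zerovalent palladium inserts into the C–Br bond, which the ortho acyl group activates, and the 1-ethoxyvinyl group is transferred under neutral conditions that leave the enolizable ketone alone; dilute acid then hydrolyses enol ether 10 to the methyl ketone.

Step 5
Reactants: 11 1-(3-acetyl-4-methylfuran-2-yl)-2-[4-(benzyloxy)phenyl]ethan-1-one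
Product: 13 racemic 6-[4-(benzyloxy)phenyl]-3-methyl-5,6-dihydrobenzofuran-4,7-dione, via dilithium bis-enolate 12 (not isolated)
Conditions: 11 added slowly to LiN(i-Pr)2 (2.3 equiv), THF, −78 °C; CuCl2 (2.2 equiv), DMF, −78 → 0 °C; pH 7 buffer
Reagents that add atoms: none
Why: Twofold deprotonation gives bis-enolate 12, in which C5 (the former acetyl methyl) and C6 (the former benzylic methylene) are both enolate carbons held on adjacent furan positions. Divalent copper should take one electron from the more electron-rich, aryl-conjugated enolate to give a benzylic α-keto radical at C6, which adds to the unsubstituted terminus C5 of the neighbouring enolate; a second equivalent of CuCl2 oxidizes the resulting ketyl-type radical anion to the 1,4-diketone. If copper instead oxidizes or chlorinates the C6 radical first, the neighbouring enolate displaces at C6 and the same C5–C6 bond results, so both orders of events converge. The closest known reaction type is the intramolecular oxidative coupling of diketone bis-enolates to cyclic 1,4-diketones with CuCl2 or FeCl3. The six-membered carbocycle closes in a 6-endo-trig mode with respect to the accepting enolate C4=C5; the 5-exo alternative would attack the oxygen-bearing carbon C4 and leave a primary radical, so it is disfavoured electronically. The one new stereocentre, C6, forms without any controlling element, as a racemate, which is of no consequence because step 6 turns it into an sp2 carbon. The step needs C–C coupling to win over the five-membered intramolecular aldol reaction, over intermolecular coupling and over further oxidation of the product. Inverse addition to excess base ensures that no mono-enolate meets a free carbonyl, the ortho arrangement on the furan makes ring closure faster than dimerization, and two equivalents of oxidant at low temperature limit onward oxidation to the quinone.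

Step 6
Reactants: 13 racemic 6-[4-(benzyloxy)phenyl]-3-methyl-5,6-dihydrobenzofuran-4,7-dione
Product: 15 6-[4-(benzyloxy)phenyl]-4,7-dimethoxy-3-methylbenzofuran, via hydroquinone tautomer 14 (not isolated)
Conditions: K2CO3, acetone (degassed, Ar), rt; Me2SO4, reflux
Reagents that add atoms: dimethyl sulfate, COS(=O)(=O)OC
Why: Base-mediated enolization followed by Williamson O-methylation: carbonate removes the acidic C6–H and proton transfer from C5 gives the aromatic hydroquinone 14 as its phenoxide; this tautomerization is far faster than alkylation, so dimethyl sulfate should meet only phenoxide oxygen, and exclusion of air keeps the phenoxide from being oxidized.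

Step 7
Reactants: 15 6-[4-(benzyloxy)phenyl]-4,7-dimethoxy-3-methylbenzofuran
Product: 17 6-[4-(benzyloxy)phenyl]-2-iodo-4,7-dimethoxy-3-methylbenzofuran, via 2-lithiobenzofuran 16 (not isolated)
Conditions: n-BuLi (1.1 equiv), THF, −78 °C; I2, −78 °C → rt
Reagents that add atoms: iodine, II
Why: Deprotonation and iodination: C2–H next to the ring oxygen is the kinetically most acidic proton of a benzofuran and should be removed at −78 °C faster than the ortho or benzylic protons of the ether groups; iodine traps the aryllithium.

Step 8
Reactants: 17 6-[4-(benzyloxy)phenyl]-2-iodo-4,7-dimethoxy-3-methylbenzofuran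
Product: 18 methyl 2-{6-[4-(benzyloxy)phenyl]-4,7-dimethoxy-3-methylbenzofuran-2-yl}acetate
Conditions: BrZnCH2CO2Me (from BrCH2CO2Me, Zn, THF), Pd2(dba)3 (cat.), XPhos (cat.), THF, 60 °C
Reagents that add atoms: methyl bromoacetate, COC(=O)CBr
Why: Palladium-catalysed coupling of a Reformatsky reagent with an aryl iodide (Negishi-type α-arylation of a zinc ester enolate): zerovalent palladium inserts into the C2–I bond, the ester enolate is transferred from zinc and reductive elimination follows; the zinc enolate is too weakly basic to deprotonate the product or attack its ester.

Step 9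
Reactants: 18 methyl 2-{6-[4-(benzyloxy)phenyl]-4,7-dimethoxy-3-methylbenzofuran-2-yl}acetate
Product: 19 phenylcandilide B, methyl 2-[6-(4-hydroxyphenyl)-4,7-dimethoxy-3-methylbenzofuran-2-yl]acetate
Conditions: H2 (1 atm), Pd/C, EtOAc–MeOH, rt
Reagents that add atoms: none
Why: Hydrogenolysis of the benzyl aryl ether over Pd/C; the tetrasubstituted C2=C3 bond of the benzofuran, the methyl ethers and the ester should not be reduced under these conditions.

## Compound list

1 | 3,4-dibromofuran | Brc1cocc1Br | starting material
2 | (4-bromofuran-3-yl)lithium | [Li]c1cocc1Br | intermediate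
3 | 3-bromo-4-methylfuran | Cc1cocc1Br | intermediate
4 | 4-(benzyloxy)phenylacetic acid | OC(=O)Cc1ccc(OCc2ccccc2)cc1 | starting material
5 | 2-[4-(benzyloxy)phenyl]-1-(1H-imidazol-1-yl)ethan-1-one | O=C(Cc1ccc(OCc2ccccc2)cc1)n1ccnc1 | intermediate
6 | 2-[4-(benzyloxy)phenyl]-N-methoxy-N-methylacetamide | CON(C)C(=O)Cc1ccc(OCc2ccccc2)cc1 | intermediate
7 | (3-bromo-4-methylfuran-2-yl)lithium | [Li]c1occ(C)c1Br | intermediate
8 | racemic lithium 2-[4-(benzyloxy)phenyl]-1-(3-bromo-4-methylfuran-2-yl)-1-[methoxy(methyl)amino]ethan-1-olate | [Li+].[O-]C(Cc1ccc(OCc2ccccc2)cc1)(N(C)OC)c1occ(C)c1Br | intermediate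
9 | 2-[4-(benzyloxy)phenyl]-1-(3-bromo-4-methylfuran-2-yl)ethan-1-one | O=C(Cc1ccc(OCc2ccccc2)cc1)c1occ(C)c1Br | intermediate
10 | 2-[4-(benzyloxy)phenyl]-1-[3-(1-ethoxyvinyl)-4-methylfuran-2-yl]ethan-1-one | CCOC(=C)c1c(C)coc1C(=O)Cc1ccc(OCc2ccccc2)cc1 | intermediate
11 | 1-(3-acetyl-4-methylfuran-2-yl)-2-[4-(benzyloxy)phenyl]ethan-1-one | CC(=O)c1c(C)coc1C(=O)Cc1ccc(OCc2ccccc2)cc1 | intermediate
12 | dilithium (Z)-2-[4-(benzyloxy)phenyl]-1-[4-methyl-3-(1-oxidovinyl)furan-2-yl]ethen-1-olate | [Li+].[Li+].C=C([O-])c1c(C)coc1/C([O-])=C/c1ccc(OCc2ccccc2)cc1 | intermediate
13 | racemic 6-[4-(benzyloxy)phenyl]-3-methyl-5,6-dihydrobenzofuran-4,7-dione | Cc1coc2c1C(=O)CC(c1ccc(OCc3ccccc3)cc1)C2=O | intermediate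
14 | 6-[4-(benzyloxy)phenyl]-3-methylbenzofuran-4,7-diol | Cc1coc2c(O)c(-c3ccc(OCc4ccccc4)cc3)cc(O)c12 | intermediate
15 | 6-[4-(benzyloxy)phenyl]-4,7-dimethoxy-3-methylbenzofuran | Cc1coc2c(OC)c(-c3ccc(OCc4ccccc4)cc3)cc(OC)c12 | intermediate
16 | {6-[4-(benzyloxy)phenyl]-4,7-dimethoxy-3-methylbenzofuran-2-yl}lithium | [Li]c1oc2c(OC)c(-c3ccc(OCc4ccccc4)cc3)cc(OC)c2c1C | intermediate
17 | 6-[4-(benzyloxy)phenyl]-2-iodo-4,7-dimethoxy-3-methylbenzofuran | Ic1oc2c(OC)c(-c3ccc(OCc4ccccc4)cc3)cc(OC)c2c1C | intermediate
18 | methyl 2-{6-[4-(benzyloxy)phenyl]-4,7-dimethoxy-3-methylbenzofuran-2-yl}acetate | COC(=O)Cc1oc2c(OC)c(-c3ccc(OCc4ccccc4)cc3)cc(OC)c2c1C | intermediate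
19 | phenylcandilide B, methyl 2-[6-(4-hydroxyphenyl)-4,7-dimethoxy-3-methylbenzofuran-2-yl]acetate | COC(=O)Cc1oc2c(OC)c(-c3ccc(O)cc3)cc(OC)c2c1C | target

## Step count and least certain steps

Total step count: 9. Longest linear sequence: 8 steps (steps 1, 3, 4, 5, 6, 7, 8 and 9, from 1); step 2 is the side branch.

**Step 5 (key step).** Three things are most likely to go wrong.
- Incomplete double enolization, so that a mono-enolate attacks the neighbouring carbonyl and closes a five-membered aldol ring.
- Intermolecular coupling of the stabilized benzylic radical, which cyclizes slowly.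
- Onward oxidation: the product is far more acidic than the starting ketone, can take a proton from unreacted enolate, aromatize and be oxidized to the quinone level.

The fallback makes the same C5–C6 bond by a polar, stepwise path. It sets out from enol ether 10, which is then isolated after the coupling of step 4 without the acid treatment. N-Bromosuccinimide in THF–H2O at 0 °C should convert the enol ether into the bromomethyl ketone 2-[4-(benzyloxy)phenyl]-1-[3-(2-bromoacetyl)-4-methylfuran-2-yl]ethan-1-one F1. Cs2CO3 in MeCN then deprotonates only the much more acidic benzylic position, and the soft, aryl-stabilized enolate carbon is expected to displace bromide in a six-membered intramolecular C-alkylation, which returns to the route at 13. Material that has gone on to the quinone is recovered by the fallback of step 6.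

**Step 3.** The likely failure is proton transfer from the benzylic methylene of amide 6 to furyllithium 7 in place of addition, which returns 3; migration of bromine around the ring is a second risk if the anion warms. The fallback sets out from 3 by way of 7 and avoids an enolizable acylating agent. Trapping 7 with N,N-dimethylformamide gives 3-bromo-4-methylfuran-2-carbaldehyde F2. Addition of 4-(benzyloxy)benzylmagnesium chloride F3, made from the commercial benzylic chloride and Mg, gives racemic 2-[4-(benzyloxy)phenyl]-1-(3-bromo-4-methylfuran-2-yl)ethan-1-ol F4. Dess–Martin oxidation returns to the route at 9.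

**Step 4.** The bromide lies between two ortho substituents, so oxidative addition and transfer from tin may be slow, and prolonged heating then favours loss of bromine by reduction and self-condensation of the enolizable ketone. The fallback installs the acetyl group first and sets out from 3. Bromine–lithium exchange (t-BuLi, Et2O, −78 °C) gives (4-methylfuran-3-yl)lithium F5, which is acylated with N-methoxy-N-methylacetamide to 1-(4-methylfuran-3-yl)ethan-1-one F6. Ethylene glycol with catalytic acid gives 2-methyl-2-(4-methylfuran-3-yl)-1,3-dioxolane F7. n-BuLi removes the α-proton next to the ketal to give [4-methyl-3-(2-methyl-1,3-dioxolan-2-yl)furan-2-yl]lithium F8, which adds to 6 to give 2-[4-(benzyloxy)phenyl]-1-[4-methyl-3-(2-methyl-1,3-dioxolan-2-yl)furan-2-yl]ethan-1-one F9. Dilute aqueous acid removes the ketal and returns to the route at 11.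

**Step 6.** Two processes threaten it: oxidation of the electron-rich hydroquinone phenoxide by traces of air, and C-methylation at C6 of the dione enolate before aromatization is complete. The fallback goes through the stable quinone on purpose and sets out from 13. Oxidation with Ag2O in Et2O, which acts on the enol form 14, gives 6-[4-(benzyloxy)phenyl]-3-methylbenzofuran-4,7-dione F10, which can be purified. Reduction with Na2S2O4 and methylation in the same flask (Me2SO4, KOH, Bu4NBr, THF–H2O) returns to the route at 15.

**Step 8.** Slow transfer of the ester enolate from zinc to palladium at the hindered, electron-rich iodide would allow loss of iodine by reduction and homocoupling; self-condensation of the zinc reagent on standing is a further risk. The fallback builds the arm from a two-carbon alcohol and sets out from 15. Lithiation as in step 7 gives 16, which is trapped with ethylene oxide and BF3·OEt2 to give 2-{6-[4-(benzyloxy)phenyl]-4,7-dimethoxy-3-methylbenzofuran-2-yl}ethan-1-ol F11. Oxidation with catalytic TEMPO and PhI(OAc)2 in MeCN–H2O gives 2-{6-[4-(benzyloxy)phenyl]-4,7-dimethoxy-3-methylbenzofuran-2-yl}acetic acid F12. Methylation of the carboxylate (MeI, K2CO3, DMF) returns to the route at 18.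

## Further compounds

F1 | step 5 | 2-[4-(benzyloxy)phenyl]-1-[3-(2-bromoacetyl)-4-methylfuran-2-yl]ethan-1-one | O=C(CBr)c1c(C)coc1C(=O)Cc1ccc(OCc2ccccc2)cc1
F2 | step 3 | 3-bromo-4-methylfuran-2-carbaldehyde | O=Cc1occ(C)c1Br
F3 | step 3 | 4-(benzyloxy)benzylmagnesium chloride | Cl[Mg]Cc1ccc(OCc2ccccc2)cc1
F4 | step 3 | racemic 2-[4-(benzyloxy)phenyl]-1-(3-bromo-4-methylfuran-2-yl)ethan-1-ol | OC(Cc1ccc(OCc2ccccc2)cc1)c1occ(C)c1Br
F5 | step 4 | (4-methylfuran-3-yl)lithium | [Li]c1cocc1C
F6 | step 4 | 1-(4-methylfuran-3-yl)ethan-1-one | CC(=O)c1cocc1C
F7 | step 4 | 2-methyl-2-(4-methylfuran-3-yl)-1,3-dioxolane | CC1(OCCO1)c1cocc1C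
F8 | step 4 | [4-methyl-3-(2-methyl-1,3-dioxolan-2-yl)furan-2-yl]lithium | [Li]c1occ(C)c1C1(C)OCCO1
F9 | step 4 | 2-[4-(benzyloxy)phenyl]-1-[4-methyl-3-(2-methyl-1,3-dioxolan-2-yl)furan-2-yl]ethan-1-one | CC1(OCCO1)c1c(C)coc1C(=O)Cc1ccc(OCc2ccccc2)cc1
F10 | step 6 | 6-[4-(benzyloxy)phenyl]-3-methylbenzofuran-4,7-dione | Cc1coc2c1C(=O)C=C(c1ccc(OCc3ccccc3)cc1)C2=O
F11 | step 8 | 2-{6-[4-(benzyloxy)phenyl]-4,7-dimethoxy-3-methylbenzofuran-2-yl}ethan-1-ol | OCCc1oc2c(OC)c(-c3ccc(OCc4ccccc4)cc3)cc(OC)c2c1C
F12 | step 8 | 2-{6-[4-(benzyloxy)phenyl]-4,7-dimethoxy-3-methylbenzofuran-2-yl}acetic acid | OC(=O)Cc1oc2c(OC)c(-c3ccc(OCc4ccccc4)cc3)cc(OC)c2c1C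
A1 | alternative 1 | racemic methyl 3-{5-[4-(benzyloxy)phenyl]-2-bromo-3,6-dimethoxyphenoxy}pent-4-enoate | COC(=O)CC(C=C)Oc1c(Br)c(OC)cc(-c2ccc(OCc3ccccc3)cc2)c1OC
A2 | alternative 1 | methyl 2-{6-[4-(benzyloxy)phenyl]-4,7-dimethoxy-3-methylbenzofuran-2-yl}acetate | COC(=O)Cc1oc2c(OC)c(-c3ccc(OCc4ccccc4)cc3)cc(OC)c2c1C
A3 | alternative 2 | methyl 2-[4,7-dimethoxy-3-methyl-6-(2-oxoethyl)benzofuran-2-yl]acetate | COC(=O)Cc1oc2c(OC)c(CC=O)cc(OC)c2c1C
A4 | alternative 2 | but-3-en-2-one | CC(=O)C=C
A5 | alternative 2 | racemic methyl 2-[4,7-dimethoxy-3-methyl-6-(4-oxocyclohex-2-en-1-yl)benzofuran-2-yl]acetate | COC(=O)Cc1oc2c(OC)c(C3C=CC(=O)CC3)cc(OC)c2c1C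
A6 | alternative 3 | 3-[4-(benzyloxy)phenyl]cyclobut-3-ene-1,2-dione | O=C1C=C(c2ccc(OCc3ccccc3)cc2)C1=O
A7 | alternative 3 | {5-[2-(tert-butyldimethylsilyloxy)ethyl]-4-methylfuran-2-yl}lithium | [Li]c1cc(C)c(CCO[Si](C)(C)C(C)(C)C)o1
A8 | alternative 3 | racemic 3-[4-(benzyloxy)phenyl]-4-{5-[2-(tert-butyldimethylsilyloxy)ethyl]-4-methylfuran-2-yl}-4-hydroxycyclobut-2-en-1-one | O=C1C=C(c2ccc(OCc3ccccc3)cc2)C1(O)c1cc(C)c(CCO[Si](C)(C)C(C)(C)C)o1
A9 | alternative 3 | 6-[4-(benzyloxy)phenyl]-2-[2-(tert-butyldimethylsilyloxy)ethyl]-3-methylbenzofuran-4,7-diol | Cc1c(CCO[Si](C)(C)C(C)(C)C)oc2c(O)c(-c3ccc(OCc4ccccc4)cc3)cc(O)c12
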